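**Retrosynthetic overview**

- The target is a 2H-chromene (benzene ring fused to a pyran ring) whose quaternary C2 carries CH3 and the chain C1'–C12'. The chain is cut at C5'–C6' (Stille coupling of an allylic bromide with an (E)-vinylstannane) and at C3'=C4' (cross-metathesis with methacrolein), which leaves a 2-(but-3-enyl)-2H-chromene.
- The strategy rests on ring carbon C3 and chain carbon C3' being the two ends of the five-atom path C3–C2–C1'–C2'–C3'. Joined as one alkene, they make a 1-methylcyclopent-2-enyl aryl ether whose carbinol carbon is C2. Ring-rearrangement metathesis with an ortho-vinyl group (future C4) then forms C3=C4, closes the pyran and opens the carbocycle to the butenyl chain.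
- That ether comes from fluoride displacement on 5-bromo-2-fluoro-3-methylbenzaldehyde by the alkoxide of (S)-1-methylcyclopent-2-enol. The formyl group activates the displacement and becomes C4; bromine marks the later 6-OH.
- Both stereocentres (C2 and C8', both S) come from one building block, (S)-dehydrolinalool, made from Sharpless epoxygeraniol. Semi-hydrogenation and ring-closing metathesis give the cyclopentenol; hydrostannation gives the C6'–C12' stannane.
- Ring order: the benzene ring is bought, the temporary cyclopentene is made by ring-closing metathesis, and the pyran ring is closed in the key step as the cyclopentene opens.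

Key step: step 11

Assumption: locants are O1, C2–C8a for the chromene and C1'–C12' outward from C2 for the chain; the target SMILES is read as (2S,8'S) with (3'E,6'E) alkenes. Because both stereocentres are drawn from one epoxide, any minor enantiomer of that epoxide would surface after the fragment coupling chiefly as a diastereomer.

**Route**

Step 1
Reactants: 1 geraniol
Product: 2 (2S,3S)-2,3-epoxygeraniol
Conditions: Ti(OiPr)4 (5 mol%), L-(+)-diethyl tartrate (7 mol%), t-BuOOH (anhydrous, isooctane), 4 Å molecular sieves, CH2Cl2, −20 °C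
Reagents that add atoms: tert-butyl hydroperoxide, CC(C)(C)OO
Why: Sharpless asymmetric epoxidation is hydroxyl-directed, so only the allylic C2=C3 alkene reacts, and the L-(+)-tartrate titanium complex delivers oxygen to the face that gives the (2S,3S) epoxide, which sets the tertiary C–O stereocentre that later becomes both C2 and C8' of the target.

Step 2
Reactants: 2 (2S,3S)-2,3-epoxygeraniol
Product: 3 (2S,3R)-3-(chloromethyl)-2-methyl-2-(4-methylpent-3-enyl)oxirane
Conditions: PPh3, CCl4, NaHCO3 (cat.), reflux
Reagents that add atoms: carbon tetrachloride, ClC(Cl)(Cl)Cl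
Why: Appel chlorination replaces the primary hydroxyl by chloride under buffered neutral conditions that leave the trisubstituted epoxide and both stereocentres untouched, the new descriptor at the CH carbon being only a change of priorities.

Step 3
Reactants: 3 (2S,3R)-3-(chloromethyl)-2-methyl-2-(4-methylpent-3-enyl)oxirane
Product: 5 (S)-3,7-dimethyloct-6-en-1-yn-3-ol, via lithium chloroalkenyl alkoxide 4 (not isolated)
Conditions: n-BuLi (3.3 equiv), THF, −40 → −20 °C; aq. NH4Cl
Reagents that add atoms: none
Why: In this base-induced fragmentation of a 2,3-epoxy chloride to a propargylic alcohol, deprotonation at the chloromethyl carbon opens the oxirane by E2 cleavage of the CH–O bond to 4, further base removes HCl to the alkyne and holds it as the acetylide, and the bond from oxygen to the quaternary carbon is never broken, so the tertiary carbinol keeps its (S) configuration.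

Step 4
Reactants: 5 (S)-3,7-dimethyloct-6-en-1-yn-3-ol
Product: 6 (S)-linalool
Conditions: H2 (1 atm), Pd/CaCO3 poisoned with Pb(OAc)2 (Lindlar catalyst), quinoline, hexane, 20 °C, stopped after 1 equiv H2
Reagents that add atoms: none
Why: Lindlar semi-hydrogenation should reduce the terminal alkyne to the vinyl group much faster than it over-reduces or touches the trisubstituted alkene, and it does not involve the stereocentre.

Step 5
Reactants: 6 (S)-linalool
Product: 7 (S)-1-methylcyclopent-2-en-1-ol
Conditions: RuCl2(H2IMes)(=CH-C6H4-2-OiPr) (second-generation Hoveyda–Grubbs catalyst, 0.5 mol%), CH2Cl2 (1 M), 20 °C; ethyl vinyl ether quench; bulb-to-bulb distillation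
Reagents that add atoms: none
Why: Ring-closing metathesis of the 1,6-diene closes the five-membered ring with loss of volatile 2-methylpropene, is helped by the free allylic hydroxyl, and leaves the quaternary carbinol stereocentre untouched.

Step 6
Reactants: 8 5-bromo-2-fluorotoluene
Product: 10 5-bromo-2-fluoro-3-methylbenzaldehyde, via aryllithium 9 (not isolated)
Conditions: LiN(iPr)2 (1.1 equiv), THF, −78 °C; DMF, −78 → 0 °C; aq. HCl
Reagents that add atoms: N,N-dimethylformamide, CN(C)C=O
Why: In this directed ortho-lithiation and formylation, fluorine is the strongest acidifying group on the ring and its only free ortho position is C3, so the amide base removes that proton at −78 °C (cold enough to prevent loss of LiF to an aryne) and DMF traps aryllithium 9 as the aldehyde.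

Step 7
Reactants: 7 (S)-1-methylcyclopent-2-en-1-ol; 10 5-bromo-2-fluoro-3-methylbenzaldehyde
Product: 11 5-bromo-3-methyl-2-{[(1S)-1-methylcyclopent-2-en-1-yl]oxy}benzaldehyde
Conditions: 7 (1.2 equiv), KN(SiMe3)2 (1.1 equiv), THF, −20 °C; then 10 in THF–DMF (4:1), −20 → 20 °C
Reagents that add atoms: none
Why: In this nucleophilic aromatic substitution by addition–elimination, the potassium alkoxide of 7 adds at the C–F carbon activated by the ortho-formyl and para-bromo groups and fluoride leaves, so the bond from oxygen to the tertiary carbon is never broken and the (S) configuration is carried over, while the tertiary alkoxide has no α-hydrogen with which to reduce the aldehyde.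

Step 8
Reactants: 11 5-bromo-3-methyl-2-{[(1S)-1-methylcyclopent-2-en-1-yl]oxy}benzaldehyde
Product: 12 5-bromo-1-methyl-2-{[(1S)-1-methylcyclopent-2-en-1-yl]oxy}-3-vinylbenzene
Conditions: Ph3PCH3Br, KOtBu, THF, 0 → 20 °C
Reagents that add atoms: methyltriphenylphosphonium bromide, C[P+](c1ccccc1)(c1ccccc1)c1ccccc1.[Br-]
Why: Wittig methylenation with the unstabilised ylide converts the aryl aldehyde into the styrene under basic conditions that the acid-sensitive tertiary allylic aryl ether tolerates.

Step 9
Reactants: 12 5-bromo-1-methyl-2-{[(1S)-1-methylcyclopent-2-en-1-yl]oxy}-3-vinylbenzene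
Product: 15 3-methyl-4-{[(1S)-1-methylcyclopent-2-en-1-yl]oxy}-5-vinylphenol, via aryllithium 13 (not isolated), via lithium aryltrimethoxyborate 14 (not isolated)
Conditions: n-BuLi (1.05 equiv), THF, −78 °C; B(OMe)3, −78 → 0 °C; H2O2 (30% aq.), NaOH aq., 0 °C
Reagents that add atoms: trimethyl borate, COB(OC)OC (its atoms stay only in 14); hydrogen peroxide, OO
Why: Bromine–lithium exchange at −78 °C is much faster than addition of the alkyllithium to the styrene, and borylation of 13 followed by boronate oxidation (1,2-aryl shift from boron to oxygen in 14) gives the phenol without acid and without a palladium catalyst that could ionise the allylic aryl ether.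

Step 10
Reactants: 15 3-methyl-4-{[(1S)-1-methylcyclopent-2-en-1-yl]oxy}-5-vinylphenol
Product: 16 tert-butyldimethyl(3-methyl-4-{[(1S)-1-methylcyclopent-2-en-1-yl]oxy}-5-vinylphenoxy)silane
Conditions: TBSCl, imidazole, DMF, 20 °C
Reagents that add atoms: tert-butyldimethylsilyl chloride, CC(C)(C)[Si](C)(C)Cl
Why: Imidazole-promoted silylation of the unhindered phenol masks the acidic, oxidation-prone hydroxyl for the metathesis, hydride, bromination and palladium steps that follow.

Step 11
Reactants: 16 tert-butyldimethyl(3-methyl-4-{[(1S)-1-methylcyclopent-2-en-1-yl]oxy}-5-vinylphenoxy)silane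
Product: 17 (S)-2-(but-3-enyl)-6-(tert-butyldimethylsilyloxy)-2,8-dimethyl-2H-chromene
Conditions: RuCl2(H2IMes)(=CH-C6H4-2-OiPr) (second-generation Hoveyda–Grubbs catalyst, 5 mol%), ethylene (1 atm), CH2Cl2 (0.01 M), 22 → 40 °C
Reagents that add atoms: none
Why: This is a ring-rearrangement metathesis in which the ruthenium carbene loads on the aryl vinyl group (or, as Ru=CH2 under ethylene, opens the cyclopentene first), adds [2+2] to the cyclopentene alkene within the molecule and cycloreverts, so that the ring carbon next to the carbinol carbon becomes C3, double-bonded to benzylic C4, while the distal ring carbon is left as a ruthenium alkylidene that ethylene cleaves to the C3'H=CH2 terminus. The closest known reaction type is the ruthenium-catalysed rearrangement of ortho-vinylaryl cycloalkenyl ethers to 2-substituted 2H-chromenes under ethylene, applied here to an ether with a fully substituted carbinol carbon. The pyran ring closes in ring-closing-metathesis mode through a ruthenacyclobutane that forms the C3=C4 bond of the six-membered ring, and the five-membered carbocycle opens in the same turnover. No stereocentre is created, because the C2–O and C2–CH3 bonds are never broken and the (S) configuration of 16 simply becomes C2 of 17. The step needs the intramolecular rearrangement to outrun oligomerisation and not to run back to 16: high dilution and ethylene, which caps every alkylidene as a vinyl group, should secure the first, and relief of cyclopentene strain and of crowding around the doubly ortho-substituted tertiary ether, together with the low metathesis reactivity of the cis C3=C4 bond beside quaternary C2, should secure the second.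

Step 12
Reactants: 17 (S)-2-(but-3-enyl)-6-(tert-butyldimethylsilyloxy)-2,8-dimethyl-2H-chromene; 18 methacrolein
Product: 19 (S,E)-5-[6-(tert-butyldimethylsilyloxy)-2,8-dimethyl-2H-chromen-2-yl]-2-methylpent-2-enal
Conditions: RuCl2(H2IMes)(PCy3)(=CHPh) (second-generation Grubbs catalyst, 5 mol%), 18 (8 equiv), CH2Cl2, 40 °C
Reagents that add atoms: none
Why: Olefin cross-metathesis between the terminal alkene and excess methacrolein, a 1,1-disubstituted electron-poor partner that is slow to homodimerise, should give the trisubstituted enal as the thermodynamically favoured (E) isomer while the cis C3=C4 ring alkene beside quaternary C2 stays inert.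

Step 13
Reactants: 19 (S,E)-5-[6-(tert-butyldimethylsilyloxy)-2,8-dimethyl-2H-chromen-2-yl]-2-methylpent-2-enal
Product: 20 (S,E)-5-[6-(tert-butyldimethylsilyloxy)-2,8-dimethyl-2H-chromen-2-yl]-2-methylpent-2-en-1-ol
Conditions: iBu2AlH (1.3 equiv), CH2Cl2, −78 °C; aq. potassium sodium tartrate
Reagents that add atoms: none
Why: 1,2-Reduction of the enal by the aluminium hydride at −78 °C should give the (E)-allylic alcohol without touching the alkene geometry, the aryl silyl ether or the chromene.

Step 14
Reactants: 20 (S,E)-5-[6-(tert-butyldimethylsilyloxy)-2,8-dimethyl-2H-chromen-2-yl]-2-methylpent-2-en-1-ol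
Product: 21 (S,E)-2-(5-bromo-4-methylpent-3-enyl)-6-(tert-butyldimethylsilyloxy)-2,8-dimethyl-2H-chromene
Conditions: CBr4, PPh3, 2,6-lutidine (0.2 equiv), CH2Cl2, −20 → 0 °C; used at once
Reagents that add atoms: carbon tetrabromide, BrC(Br)(Br)Br
Why: Appel bromination of the primary allylic alcohol goes by direct displacement on the alkoxyphosphonium salt under neutral conditions, so the (E) geometry should be kept and the acid-sensitive chromene and silyl ether should survive.

Step 15
Reactants: 5 (S)-3,7-dimethyloct-6-en-1-yn-3-ol
Product: 22 (S,E)-3,7-dimethyl-1-(tributylstannyl)octa-1,6-dien-3-ol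
Conditions: Bu3SnH (1.2 equiv), Pd2(dba)3 (0.5 mol%), Cy3P·HBF4 (2 mol%), iPr2NEt (4 mol%), CH2Cl2, 0 °C
Reagents that add atoms: tributyltin hydride, CCCC[SnH](CCCC)CCCC
Why: Palladium-catalysed hydrostannation adds Sn–H syn across the terminal alkyne, and the bulky phosphine together with the fully substituted propargylic carbon should place tin on the terminal carbon to give the (E)-vinylstannane under non-radical conditions that avoid cyclisation onto the remote alkene.

Step 16
Reactants: 21 (S,E)-2-(5-bromo-4-methylpent-3-enyl)-6-(tert-butyldimethylsilyloxy)-2,8-dimethyl-2H-chromene; 22 (S,E)-3,7-dimethyl-1-(tributylstannyl)octa-1,6-dien-3-ol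
Product: 23 (3E,6E,8S)-1-[(2S)-6-(tert-butyldimethylsilyloxy)-2,8-dimethyl-2H-chromen-2-yl]-4,8,12-trimethyltrideca-3,6,11-trien-8-ol
Conditions: Pd2(dba)3 (2.5 mol%), AsPh3 (10 mol%), DMF, 20 → 40 °C
Reagents that add atoms: none
Why: In this Stille coupling, zerovalent palladium ionises the allylic bromide to a π-allyl complex, the vinylstannane transmetalates with retention of its (E) geometry and reductive elimination at the less hindered primary terminus should give the skipped (3'E,6'E)-diene, with the free tertiary alcohol, the aryl silyl ether and both stereocentres as spectators.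

Step 17
Reactants: 23 (3E,6E,8S)-1-[(2S)-6-(tert-butyldimethylsilyloxy)-2,8-dimethyl-2H-chromen-2-yl]-4,8,12-trimethyltrideca-3,6,11-trien-8-ol
Product: 24 (S)-2-[(3E,6E,8S)-8-hydroxy-4,8,12-trimethyltrideca-3,6,11-trienyl]-2,8-dimethyl-2H-chromen-6-ol (CNP0155965.1)
Conditions: Bu4NF (1.1 equiv), THF, 0 °C; aq. NH4Cl
Reagents that add atoms: none
Why: Fluoride-mediated desilylation cleaves the aryl silyl ether through the strong Si–F bond and the good phenoxide leaving group, under conditions too mild to ionise the tertiary allylic alcohol or the chromene ether.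

**Compound list**

1 | geraniol | CC(C)=CCC/C(C)=C/CO | starting material
2 | (2S,3S)-2,3-epoxygeraniol | CC(C)=CCC[C@]1(C)O[C@H]1CO | intermediate
3 | (2S,3R)-3-(chloromethyl)-2-methyl-2-(4-methylpent-3-enyl)oxirane | CC(C)=CCC[C@]1(C)O[C@H]1CCl | intermediate
4 | lithium (3S,1E)-1-chloro-3,7-dimethylocta-1,6-dien-3-olate (E geometry assumed from anti elimination) | CC(C)=CCC[C@](C)([O-])/C=C/Cl.[Li+] | intermediate
5 | (S)-3,7-dimethyloct-6-en-1-yn-3-ol ((S)-dehydrolinalool) | CC(C)=CCC[C@](C)(O)C#C | intermediate
6 | (S)-linalool | CC(C)=CCC[C@](C)(O)C=C | intermediate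
7 | (S)-1-methylcyclopent-2-en-1-ol | C[C@@]1(O)C=CCC1 | intermediate
8 | 5-bromo-2-fluorotoluene | Cc1cc(Br)ccc1F | starting material
9 | (5-bromo-2-fluoro-3-methylphenyl)lithium | [Li]c1cc(Br)cc(C)c1F | intermediate
10 | 5-bromo-2-fluoro-3-methylbenzaldehyde | O=Cc1cc(Br)cc(C)c1F | intermediate
11 | 5-bromo-3-methyl-2-{[(1S)-1-methylcyclopent-2-en-1-yl]oxy}benzaldehyde | O=Cc1cc(Br)cc(C)c1O[C@]1(C)C=CCC1 | intermediate
12 | 5-bromo-1-methyl-2-{[(1S)-1-methylcyclopent-2-en-1-yl]oxy}-3-vinylbenzene | C=Cc1cc(Br)cc(C)c1O[C@]1(C)C=CCC1 | intermediate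
13 | (3-methyl-4-{[(1S)-1-methylcyclopent-2-en-1-yl]oxy}-5-vinylphenyl)lithium | [Li]c1cc(C=C)c(O[C@]2(C)C=CCC2)c(C)c1 | intermediate
14 | lithium trimethoxy(3-methyl-4-{[(1S)-1-methylcyclopent-2-en-1-yl]oxy}-5-vinylphenyl)borate | CO[B-](OC)(OC)c1cc(C=C)c(O[C@]2(C)C=CCC2)c(C)c1.[Li+] | intermediate
15 | 3-methyl-4-{[(1S)-1-methylcyclopent-2-en-1-yl]oxy}-5-vinylphenol | C=Cc1cc(O)cc(C)c1O[C@]1(C)C=CCC1 | intermediate
16 | tert-butyldimethyl(3-methyl-4-{[(1S)-1-methylcyclopent-2-en-1-yl]oxy}-5-vinylphenoxy)silane | C=Cc1cc(O[Si](C)(C)C(C)(C)C)cc(C)c1O[C@]1(C)C=CCC1 | intermediate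
17 | (S)-2-(but-3-enyl)-6-(tert-butyldimethylsilyloxy)-2,8-dimethyl-2H-chromene | C=CCC[C@@]1(C)C=Cc2cc(O[Si](C)(C)C(C)(C)C)cc(C)c2O1 | intermediate
18 | methacrolein | C=C(C)C=O | starting material
19 | (S,E)-5-[6-(tert-butyldimethylsilyloxy)-2,8-dimethyl-2H-chromen-2-yl]-2-methylpent-2-enal | O=C/C(C)=C/CC[C@@]1(C)C=Cc2cc(O[Si](C)(C)C(C)(C)C)cc(C)c2O1 | intermediate
20 | (S,E)-5-[6-(tert-butyldimethylsilyloxy)-2,8-dimethyl-2H-chromen-2-yl]-2-methylpent-2-en-1-ol | OC/C(C)=C/CC[C@@]1(C)C=Cc2cc(O[Si](C)(C)C(C)(C)C)cc(C)c2O1 | intermediate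
21 | (S,E)-2-(5-bromo-4-methylpent-3-enyl)-6-(tert-butyldimethylsilyloxy)-2,8-dimethyl-2H-chromene | BrC/C(C)=C/CC[C@@]1(C)C=Cc2cc(O[Si](C)(C)C(C)(C)C)cc(C)c2O1 | intermediate
22 | (S,E)-3,7-dimethyl-1-(tributylstannyl)octa-1,6-dien-3-ol | CC(C)=CCC[C@](C)(O)/C=C/[Sn](CCCC)(CCCC)CCCC | intermediate
23 | (3E,6E,8S)-1-[(2S)-6-(tert-butyldimethylsilyloxy)-2,8-dimethyl-2H-chromen-2-yl]-4,8,12-trimethyltrideca-3,6,11-trien-8-ol | CC(C)=CCC[C@](C)(O)/C=C/C/C(C)=C/CC[C@@]1(C)C=Cc2cc(O[Si](C)(C)C(C)(C)C)cc(C)c2O1 | intermediate
24 | (S)-2-[(3E,6E,8S)-8-hydroxy-4,8,12-trimethyltrideca-3,6,11-trienyl]-2,8-dimethyl-2H-chromen-6-ol | CC(C)=CCC[C@](C)(O)/C=C/C/C(C)=C/CC[C@@]1(C)C=Cc2cc(O)cc(C)c2O1 | target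

**Step count**

Total: 17 steps. Longest linear sequence: 15 steps from geraniol (steps 1–5, 7–14, 16, 17).

**Steps most likely to fail**

1. Step 11 (ring-rearrangement metathesis). The ruthenium alkylidene may fail to open the hindered, only weakly strained cyclopentene beside the quaternary carbinol carbon, or ring-opened alkylidenes may couple between molecules faster than they close the pyran.
Fallback, setting out from 6 and 10 and returning to the route at 20: the alkene that ring opening was to deliver is carried in from the start. The potassium alkoxide of (S)-linalool 6 displaces fluoride from 10 (KN(SiMe3)2, THF–DMF) to give 5-bromo-2-{[(3S)-3,7-dimethylocta-1,6-dien-3-yl]oxy}-3-methylbenzaldehyde F1. Wittig methylenation gives 5-bromo-2-{[(3S)-3,7-dimethylocta-1,6-dien-3-yl]oxy}-1-methyl-3-vinylbenzene F2. Bromine–lithium exchange, borylation and peroxide oxidation as in step 9 give 4-{[(3S)-3,7-dimethylocta-1,6-dien-3-yl]oxy}-3-methyl-5-vinylphenol F3, which is silylated to tert-butyl(4-{[(3S)-3,7-dimethylocta-1,6-dien-3-yl]oxy}-3-methyl-5-vinylphenoxy)dimethylsilane F4. Plain ring-closing metathesis between the two monosubstituted alkenes with RuCl2(PCy3)2(=CHPh) (first-generation Grubbs catalyst), which is slow to engage the trisubstituted alkene, closes the pyran to (S)-6-(tert-butyldimethylsilyloxy)-2,8-dimethyl-2-(4-methylpent-3-enyl)-2H-chromene F5. Allylic oxidation with SeO2 (cat.) and t-BuOOH in CH2Cl2 then hydroxylates the (E)-methyl group of the terminal trisubstituted alkene to give 20; any over-oxidised enal 19 would be returned to 20 by step 13.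

2. Step 7 (fluoride displacement). The bulky tertiary alkoxide may add too slowly at a C–F carbon flanked by methyl and formyl groups, while reversible alkoxide addition to the aldehyde and base-induced loss of the sensitive allylic alcohol compete.
Fallback, setting out from 10 and returning at 11: the activating group is changed to a nitrile, which is smaller, cannot take up alkoxide and activates at least as strongly. Oxidative ammonolysis with I2 and aqueous NH3 in THF converts 10 into 5-bromo-2-fluoro-3-methylbenzonitrile F6. The potassium alkoxide of 7 displaces fluoride to give 5-bromo-3-methyl-2-{[(1S)-1-methylcyclopent-2-en-1-yl]oxy}benzonitrile F7. Reduction with iBu2AlH in toluene at −78 °C and hydrolysis of the aluminium aldimine with aqueous tartaric acid give 11.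

3. Step 16 (Stille coupling). The π-allyl palladium intermediate may scramble (allylic transposition to the branched isomer, erosion of the (E) trisubstituted alkene), the stannane may be protodestannylated or homocoupled, and the skipped diene may migrate into conjugation.
Fallback, setting out from 21 and 5 and returning at 23: the fragments are joined at the alkyne stage and the C6'=C7' geometry is set afterwards. Copper-mediated alkynylation of bromide 21 with the terminal alkyne 5 (CuI, K2CO3, NaI, DMF, 20 °C) gives (6S,10E)-13-[(2S)-6-(tert-butyldimethylsilyloxy)-2,8-dimethyl-2H-chromen-2-yl]-2,6,10-trimethyltrideca-2,10-dien-7-yn-6-ol F8. NaAlH2(OCH2CH2OMe)2 in THF (0 → 20 °C) then reduces the propargylic alcohol by hydroxyl-directed trans-hydroalumination to the (E)-allylic alcohol 23; should the hydride also remove the aryl silyl group, 24 would be obtained directly.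

**Further compounds**

F1 | step 11 | 5-bromo-2-{[(3S)-3,7-dimethylocta-1,6-dien-3-yl]oxy}-3-methylbenzaldehyde | CC(C)=CCC[C@](C)(Oc1c(C)cc(Br)cc1C=O)C=C
F2 | step 11 | 5-bromo-2-{[(3S)-3,7-dimethylocta-1,6-dien-3-yl]oxy}-1-methyl-3-vinylbenzene | CC(C)=CCC[C@](C)(Oc1c(C)cc(Br)cc1C=C)C=C
F3 | step 11 | 4-{[(3S)-3,7-dimethylocta-1,6-dien-3-yl]oxy}-3-methyl-5-vinylphenol | CC(C)=CCC[C@](C)(Oc1c(C)cc(O)cc1C=C)C=C
F4 | step 11 | tert-butyl(4-{[(3S)-3,7-dimethylocta-1,6-dien-3-yl]oxy}-3-methyl-5-vinylphenoxy)dimethylsilane | CC(C)=CCC[C@](C)(Oc1c(C)cc(O[Si](C)(C)C(C)(C)C)cc1C=C)C=C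
F5 | step 11 | (S)-6-(tert-butyldimethylsilyloxy)-2,8-dimethyl-2-(4-methylpent-3-enyl)-2H-chromene | CC(C)=CCC[C@@]1(C)C=Cc2cc(O[Si](C)(C)C(C)(C)C)cc(C)c2O1
F6 | step 7 | 5-bromo-2-fluoro-3-methylbenzonitrile | Cc1cc(Br)cc(C#N)c1F
F7 | step 7 | 5-bromo-3-methyl-2-{[(1S)-1-methylcyclopent-2-en-1-yl]oxy}benzonitrile | Cc1cc(Br)cc(C#N)c1O[C@]1(C)C=CCC1
F8 | step 16 | (6S,10E)-13-[(2S)-6-(tert-butyldimethylsilyloxy)-2,8-dimethyl-2H-chromen-2-yl]-2,6,10-trimethyltrideca-2,10-dien-7-yn-6-ol | CC(C)=CCC[C@](C)(O)C#CC/C(C)=C/CC[C@@]1(C)C=Cc2cc(O[Si](C)(C)C(C)(C)C)cc(C)c2O1
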